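## Structural features

The target is a linear hexamer of acylphloroglucinol units: six six-membered carbocycles, rings A to F, joined head to tail by five CH2 bridges. Ring A is a dearomatised 2-butanoylfilicinic acid, a 4,4-dimethylcyclohexadienone that is an enolised β-triketone with a quaternary CMe2 carbon. Rings B to E are four identical, fully substituted 3-butanoyl-2,4,6-trihydroxyphenylene units with two bridges each, and ring F is a 3-butanoyl-2,4,6-trihydroxy-5-methylphenyl terminus. There is no stereocentre, so no stereocentres stand next to each other and the problem is one of regiochemistry and sequence only. The fragile elements are the diarylmethane bridges between very electron-rich rings (reversible through o-quinone methides in base or on heating, open to ipso-protonation in acid), the air-sensitive polyphenols, the enolised triketone of ring A, and the six ketones, which exclude organolithium chemistry once they are present. The real difficulty is to join six almost identical polyfunctional nucleophiles in a fixed order without statistical oligomerisation, and to place exactly one butanoyl group on each ring. The key step exploits ring E, where three oxygen-bearing carbons alternate with the carbon destined for butanoyl and with the two carbons that carry the CH2 links to rings D and F. These six atoms map onto the four ring carbons of a 3-siloxycyclobutenone carrying the ring D arm on C2 and the two sp carbons of a siloxyalkyne carrying the ring F arm.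

## Logic of the disconnections

49 to 33 and 47. The bond cut joins the CH2 carbon on ring C to the only unsubstituted carbon of ring D. This divides the hexamer into two trimers, one of which (33) is what the ring E annulation delivers, and each partner has a single reactive site, so no positional isomers can form. The forward step must generate an o-quinone methide on ring C under conditions mild enough not to reopen the four existing bridges.

47 to 46 and 43. The C–C bond between ring C and the aminomethyl carbon is cut (Mannich transform). The bridge carbon is thereby stored on one partner in an isolable, latent electrophilic form, which avoids the homodimers of a three-component formaldehyde condensation. The forward step needs aminomethylation at the one free carbon of ring C only.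

46 to 39, 42 and 43. Both C–C bonds of the CH2 bridge between rings A and B are cut. 42 is symmetrical, so either ring can become ring B, and 39 has one nucleophilic carbon; the electrophile is placed on 39 because its methylidene trione has no free carbon and cannot oligomerise. Mono-alkylation of 42 has to be enforced by using 42 in excess.

42 to two molecules of 36 and 40. The two aryl–CH2 bonds of the bridge are cut, which reduces the dimer to one monomer. Because 36 has two free ring carbons, the forward condensation needs excess 36 to stop at the dimer.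

39 to 36 and two molecules of 37. The two C–CH3 bonds at the quaternary carbon are cut, so ring A comes from the same monomer as rings B and C. The forward step must put both methyl groups on one carbon (dearomatising gem-dimethylation) and tolerate separation from other methylation levels.

36 to 34 and 35. The aryl–carbonyl bond is cut, leading to two bulk chemicals. The forward acylation must stop after one acyl group, which the deactivating ketone ensures.

33 to 31 and 32. Three aryl–carbonyl bonds, one on each of rings D, E and F, are cut together. Ketones cannot pass through acetylide and ynolate chemistry, so they enter after the annulation, and one operation for all three saves steps. Rings E and F have one free carbon each and ring D has two equivalent ones; the first acyl group deactivates its ring, so stoichiometric control should leave one CH on ring D. The acid must be mild enough not to move the two bridges.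

31 to 30 to 29. Six O–benzyl bonds and two O–silyl bonds are cut. Benzyl ethers are chosen for the arms because they survive acetylide, ketene and thermal chemistry and leave under neutral hydrogenolysis, which cannot touch the diarylmethane links. The forward steps need fluoride that spares benzyl ethers and hydrogenolysis that spares the rings.

29 to 14 and 24 (key disconnection). Three ring E bonds are cut: hydroxyl-bearing carbon to the carbon carrying the ring F arm, siloxy-bearing carbon to the carbon carrying the ring D arm, and hydroxyl-bearing carbon to the unsubstituted CH. Ring E disappears and the two arms are separated into partners of equal complexity. The forward step needs the [2+2] regiochemistry of a ketene with an ynol ether and must overcome the bulk of two 2,6-bis(benzyloxy)benzyl groups.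

14 to 11 and 13 (made from 12). The two cyclobutenone bonds formed from the ketene unit are cut, so 14 and 24 come from one compound class. The forward step needs a regioselective [2+2] cycloaddition and gentle handling of the silyl enol ether.

11 to 6, 7 and 8; likewise 24 to 21, 7 and 8. The C(sp)–O and O–Si bonds are cut. Oxidation of an acetylide is preferred to ester homologation because it uses one equivalent of alkyllithium, so six benzyl ethers and an acidic benzylic CH2 are not exposed to excess base. The forward step needs O-silylation of the ynolate, which the bulky silyl group secures.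

6 to 5 to 3 and 4; likewise 21 to 20 to 19 and 4. The benzylic C–O bond and then the C(benzylic)–C(sp) bond are cut. The three-carbon arm is thereby reduced to an aldehyde and an ethynyl nucleophile. The forward deoxygenation must deliver hydride to the benzylic carbon of a propargylic cation.

3 to 1 and 2; 19 to 18 and 2; 18 to 15 and 16. Three O–benzyl bonds and, for ring F, the aryl–CHO bond are cut. Formylation precedes benzylation because the formyl group suppresses C-benzylation. The forward steps need O-selective alkylation and a single formylation of two equivalent positions.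

## Other disconnections considered

Alternative 1: The cut is made in each of rings C and D at the bond between the butanoyl-bearing carbon and the hydroxylated carbon next to the bridge-bearing carbon. In the forward direction Mg(OMe)2 in methanol would open both lactones of 3,3'-methylenebis[4-hydroxy-6-(2-oxopentyl)-2H-pyran-2-one] A1, and each triketo ester chain would close by Claisen condensation of its doubly activated side-chain CH2 onto the ester carbon, giving 3,3'-methylenebis(2,4,6-trihydroxybutyrophenone) A2.
- In favour: two aromatic rings arise with butanoyl groups, oxygens and bridge in place, without Friedel–Crafts acylation or protecting groups, driven by aromatisation.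
- Against: A2 has the same constitution as 42, which the chosen route reaches in one step from 36 and 40. A1 needs several steps and its own formaldehyde condensation. A2 has two equivalent free carbons, so attaching the A–B side at one end and the E–F side at the other needs two statistical mono-functionalisations. Rings E and F are not addressed.
- Comparison: on structure, alternative 1 is better than the chosen plan in placing the acyl groups of its two rings without ambiguity, where the chosen plan relies on a late triple acylation. On mechanism it is the safer reaction, closer to known polyketide-type cyclisations than the hindered benzannulation. On step economy it is worse, and it leaves the ordering problem unsolved.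

Alternative 2: The cut is made in ring F at the bond from the methyl-bearing carbon to the ethoxy-bearing carbon and at the bond from the butanoyl-bearing carbon to the hydroxylated carbon next to the arm-bearing carbon. In the forward direction the dienolate of 3-methyl-5-[2,4,6-tris(benzyloxy)benzyl]oxane-2,4,6-trione A3 would add to 1-ethoxyhex-1-yn-3-one A4, the distal anhydride carbonyl would acylate the resulting carbanion, and decarboxylation would aromatise the ring to the mono ethyl ether A5.
- In favour: ring F arrives with methyl, butanoyl and the ring E arm in defined positions and needs no later acylation. If the other α-carbon of A3 were the donor, the regioisomer would converge on the same triol after de-ethylation.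
- Against: A3, an oxoglutaric anhydride with two different α-substituents, is a labile, strongly enolised species with no simple preparation. The annulation is established for benzo-fused anhydrides more than for acyclic ones. The ethyl ether needs a Lewis acid dealkylation. The ring made is the terminal one, which is bought in aromatic form as 15, so rings E to A would then be added one by one.
- Comparison: on structure, alternative 2 is better for ring F alone, because its butanoyl group is placed with certainty. On mechanism it is about equal in risk to the chosen key step, both being extrapolations. On step economy and convergence it is worse, since the chosen step forms a central ring and joins two arms at once.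

Alternative 3: The cut is made in ring A at the bond between the butanoyl-bearing carbon and the oxygenated carbon next to CMe2. In the forward direction NaH would deprotonate C6 of methyl 2,2-dimethyl-3,5,7-trioxo-4-[2,4,6-tris(benzyloxy)benzyl]decanoate A6, and Dieckmann closure onto the ester would give the ring A compound A7 carrying the protected ring B arm.
- In favour: the quaternary CMe2 carbon comes from a building block, so the over- and under-methylation of step 16 does not arise, and the A–B bridge is fixed without formaldehyde.
- Against: A6 is a branched tetracarbonyl chain that needs a multistep polyanion synthesis. It can close through oxygen to pyranones, and its non-enolisable 2,2-dimethyl-3-oxo ester is open to retro-Claisen cleavage by the methoxide released. Ring B in A7 still needs debenzylation, mono-acylation and bridging.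
- Comparison: on structure, alternative 3 is better than step 16 of the chosen plan in the selectivity of making ring A. On mechanism it is an equally well-known reaction type but on a more fragile substrate. On step economy it is worse, because 39 is two steps from 34 and ring A is one terminal ring of six.

Key step: step 11

Remarks on the chemistry:
- Ring A is written as one enol tautomer. The target has no stereocentre; 5, 20 and 26 are racemic and their stereocentres disappear in the following transformation.
- No constitutional error was found in the annulation partners 14 and 24 or in the product 29. By its locants the four-membered intermediate 26 is a 4-vinylcyclobut-2-en-1-one.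
- Lithium and magnesium species are drawn covalently.
- Ketene is generated from acetone in a hot-filament generator and used as a gas stream.

## Steps

Step 1
Reactants: 1 2,4,6-trihydroxybenzaldehyde; 2 benzyl bromide
Product: 3 2,4,6-tris(benzyloxy)benzaldehyde
Conditions: BnBr (3.6 equiv), K2CO3, DMF, 60 °C
Reagents that add atoms: benzyl bromide, BrCc1ccccc1
Why: Williamson ether synthesis; the formyl group lowers the carbon nucleophilicity of the ring, so the three phenoxides should be alkylated on oxygen.

Step 2
Reactants: 3 2,4,6-tris(benzyloxy)benzaldehyde; 4 ethynylmagnesium bromide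
Product: 5 rac-1-[2,4,6-tris(benzyloxy)phenyl]prop-2-yn-1-ol
Conditions: HC≡CMgBr (1.3 equiv), THF, 0 °C; then H2O
Reagents that add atoms: ethynylmagnesium bromide, C#C[Mg]Br
Why: Grignard 1,2-addition to the aldehyde; the carbinol carbon is formed racemic and is removed in step 3; the acid-labile alcohol is taken on crude after a neutral quench.

Step 3
Reactants: 5 rac-1-[2,4,6-tris(benzyloxy)phenyl]prop-2-yn-1-ol
Product: 6 1,3,5-tris(benzyloxy)-2-(prop-2-yn-1-yl)benzene
Conditions: Et3SiH (3 equiv), CF3CO2H (2 equiv), CH2Cl2, −40 → 0 °C, slow addition of 5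
Reagents that add atoms: none
Why: Ionic hydrogenation; the trialkoxyphenyl group stabilises the propargylic cation, which should take hydride from the silane at the benzylic carbon; low temperature, excess silane and slow addition disfavour Friedel–Crafts self-alkylation and loss of benzyl groups.

Step 4
Reactants: 6 1,3,5-tris(benzyloxy)-2-(prop-2-yn-1-yl)benzene; 7 tert-butyl hydroperoxide; 8 chlorotriisopropylsilane
Product: 11 triisopropyl({3-[2,4,6-tris(benzyloxy)phenyl]prop-1-yn-1-yl}oxy)silane, via lithium acetylide 9 (not isolated), via lithium ynolate 10 (not isolated)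
Conditions: n-BuLi (1.0 equiv), THF, −78 °C; t-BuOOLi [t-BuOOH + LiN(SiMe3)2, THF, −78 °C], then 0 °C; i-Pr3SiCl, −78 → 0 °C
Reagents that add atoms: tert-butyl hydroperoxide, CC(C)(C)OO; chlorotriisopropylsilane, CC(C)[Si](Cl)(C(C)C)C(C)C
Why: Electrophilic oxygenation of a lithium acetylide by lithium tert-butyl peroxide gives the ynolate, and the bulky silyl chloride should silylate it on oxygen; this known route to siloxyalkynes uses one equivalent of alkyllithium, so the benzyl ethers see no excess base.

Step 5
Reactants: 11 triisopropyl({3-[2,4,6-tris(benzyloxy)phenyl]prop-1-yn-1-yl}oxy)silane; 12 acetone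
Product: 14 2-[2,4,6-tris(benzyloxy)benzyl]-3-(triisopropylsilyloxy)cyclobut-2-en-1-one, via ketene 13 (not isolated)
Conditions: ketene (acetone pyrolysis, hot-filament generator) passed into 11, CH2Cl2, 0 °C → rt
Reagents that add atoms: acetone, CC(C)=O (delivers C2H2O as ketene 13, C=C=O)
Why: [2+2] cycloaddition of ketene with an ynol ether; the nucleophilic alkyne carbon attacks the ketene carbonyl carbon, which should give the 2-substituted 3-siloxycyclobutenone as the only regioisomer, as known for triisopropylsilyl ynol ethers.

Step 6
Reactants: 15 2-methylphloroglucinol; 16 N,N-dimethylformamide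
Product: 18 2,4,6-trihydroxy-3-methylbenzaldehyde, via aryl iminium chloride 17 (not isolated)
Conditions: POCl3 (1.1 equiv), DMF, EtOAc, 0 °C → rt; then H2O, 50 °C
Reagents that add atoms: N,N-dimethylformamide, CN(C)C=O; water, O
Why: Vilsmeier–Haack formylation; the two free ring carbons are equivalent and the iminium group deactivates the ring against a second attack.

Step 7
Reactants: 18 2,4,6-trihydroxy-3-methylbenzaldehyde; 2 benzyl bromide
Product: 19 2,4,6-tris(benzyloxy)-3-methylbenzaldehyde
Conditions: BnBr (3.6 equiv), K2CO3, DMF, 60 °C
Reagents that add atoms: benzyl bromide, BrCc1ccccc1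
Why: Williamson ether synthesis, O-selective for the same reason as in step 1.

Step 8
Reactants: 19 2,4,6-tris(benzyloxy)-3-methylbenzaldehyde; 4 ethynylmagnesium bromide
Product: 20 rac-1-[2,4,6-tris(benzyloxy)-3-methylphenyl]prop-2-yn-1-ol
Conditions: HC≡CMgBr (1.3 equiv), THF, 0 °C; then H2O
Reagents that add atoms: ethynylmagnesium bromide, C#C[Mg]Br
Why: Grignard 1,2-addition; the racemic carbinol carbon is removed in step 9.

Step 9
Reactants: 20 rac-1-[2,4,6-tris(benzyloxy)-3-methylphenyl]prop-2-yn-1-ol
Product: 21 1,3,5-tris(benzyloxy)-2-methyl-4-(prop-2-yn-1-yl)benzene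
Conditions: Et3SiH (3 equiv), CF3CO2H (2 equiv), CH2Cl2, −40 → 0 °C, slow addition of 20
Reagents that add atoms: none
Why: Ionic hydrogenation of the stabilised propargylic cation, as in step 3.

Step 10
Reactants: 21 1,3,5-tris(benzyloxy)-2-methyl-4-(prop-2-yn-1-yl)benzene; 7 tert-butyl hydroperoxide; 8 chlorotriisopropylsilane
Product: 24 triisopropyl({3-[2,4,6-tris(benzyloxy)-3-methylphenyl]prop-1-yn-1-yl}oxy)silane, via lithium acetylide 22 (not isolated), via lithium ynolate 23 (not isolated)
Conditions: n-BuLi (1.0 equiv), THF, −78 °C; t-BuOOLi [t-BuOOH + LiN(SiMe3)2, THF, −78 °C], then 0 °C; i-Pr3SiCl, −78 → 0 °C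
Reagents that add atoms: tert-butyl hydroperoxide, CC(C)(C)OO; chlorotriisopropylsilane, CC(C)[Si](Cl)(C(C)C)C(C)C
Why: Acetylide oxygenation and O-silylation of the ynolate, as in step 4.

Step 11
Reactants: 14 2-[2,4,6-tris(benzyloxy)benzyl]-3-(triisopropylsilyloxy)cyclobut-2-en-1-one; 24 triisopropyl({3-[2,4,6-tris(benzyloxy)-3-methylphenyl]prop-1-yn-1-yl}oxy)silane
Product: 29 2-[2,4,6-tris(benzyloxy)-3-methylbenzyl]-4-[2,4,6-tris(benzyloxy)benzyl]-3,5-bis(triisopropylsilyloxy)phenol, via siloxyvinylketene 25 (not isolated), via vinylcyclobutenone 26 (not isolated), via dienylketene 27 (not isolated), via cyclohexadienone 28 (not isolated)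
Conditions: 24 (1.3 equiv), toluene (0.1 M), 80 → 110 °C, Ar
Reagents that add atoms: none
Why: Heating opens 14 by 4π electrocyclic cleavage of the bond between its carbonyl carbon and its CH2 carbon to give siloxyvinylketene 25. The polarised ynol ether 24 adds across the ketene C=C in a [2+2] cycloaddition: its nucleophilic carbon, bearing the ring F arm, bonds to the ketene carbon, and its oxygen-bearing carbon bonds to the ketene α-carbon, bearing the ring D arm, to give 26. A second 4π opening of 26 gives dienylketene 27, which closes ring E by a thermally allowed disrotatory 6π electrocyclisation between the ketene carbon and the terminal CH2 to give 28, and enolisation gives phenol 29. The closest known reaction type is the Danheiser benzannulation of 3-oxygenated cyclobutenones with siloxyalkynes, which leads to phloroglucinol derivatives. No stereocentre survives, since the quaternary carbon of 26 is racemic and becomes sp2 on ring opening. The selectivity needed is the regiochemistry of the [2+2] step, secured by the donor oxygen of 24 and the electrophilic ketene carbon of 25, so that the two arms end on ring carbons separated by one siloxy-bearing carbon and the unsubstituted carbon lies between OH and OSi. A modest excess of 24 and moderate dilution should favour capture of 25 by the alkyne over its dimerisation or its addition to the phenol of 29.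

Step 12
Reactants: 29 2-[2,4,6-tris(benzyloxy)-3-methylbenzyl]-4-[2,4,6-tris(benzyloxy)benzyl]-3,5-bis(triisopropylsilyloxy)phenol
Product: 30 2-[2,4,6-tris(benzyloxy)-3-methylbenzyl]-4-[2,4,6-tris(benzyloxy)benzyl]benzene-1,3,5-triol
Conditions: Bu4NF (2.5 equiv), AcOH (2.5 equiv), THF, 0 °C → rt
Reagents that add atoms: none
Why: Fluoride cleavage of aryl silyl ethers; acetic acid buffers the phenoxides so that the electron-rich triol is not oxidised, and benzyl ethers are inert.

Step 13
Reactants: 30 2-[2,4,6-tris(benzyloxy)-3-methylbenzyl]-4-[2,4,6-tris(benzyloxy)benzyl]benzene-1,3,5-triol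
Product: 31 2-(2,4,6-trihydroxy-3-methylbenzyl)-4-(2,4,6-trihydroxybenzyl)benzene-1,3,5-triol
Conditions: H2 (1 atm), 10% Pd/C, EtOAc–MeOH, rt; product kept under Ar
Reagents that add atoms: none
Why: Hydrogenolysis of six benzyl ethers under neutral conditions; the diarylmethane C–C bonds are not cleaved, and the air-sensitive nonaphenol is used at once.

Step 14
Reactants: 31 2-(2,4,6-trihydroxy-3-methylbenzyl)-4-(2,4,6-trihydroxybenzyl)benzene-1,3,5-triol; 32 butanoic anhydride
Product: 33 1-{3-[3-butanoyl-5-(3-butanoyl-2,4,6-trihydroxy-5-methylbenzyl)-2,4,6-trihydroxybenzyl]-2,4,6-trihydroxyphenyl}butan-1-one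
Conditions: (PrCO)2O (3.2 equiv), BF3·OEt2, 1,4-dioxane, rt → 40 °C; then H2O–MeOH, 40 °C
Reagents that add atoms: butanoic anhydride, CCCC(=O)OC(=O)CCC
Why: Friedel–Crafts C-acylation of phloroglucinol rings promoted by BF3, with any aryl butanoate shifting to carbon by Fries rearrangement under the same conditions. Rings E and F have one free carbon each and ring D two equivalent ones, and the chelated ketone deactivates its ring, so stoichiometric anhydride should give one butanoyl group per ring and leave one CH on ring D.

Step 15
Reactants: 34 phloroglucinol; 35 butanoyl chloride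
Product: 36 1-(2,4,6-trihydroxyphenyl)butan-1-one
Conditions: PrCOCl (1.0 equiv), AlCl3 (3 equiv), PhNO2–CH2Cl2, 0 → 40 °C; then ice, HCl
Reagents that add atoms: butanoyl chloride, CCCC(Cl)=O
Why: Friedel–Crafts acylation; the acyl group deactivates the ring, so the reaction should stop at the monoketone.

Step 16
Reactants: 36 1-(2,4,6-trihydroxyphenyl)butan-1-one; 37 iodomethane
Product: 39 2-butanoyl-3,5-dihydroxy-4,4-dimethylcyclohexa-2,5-dien-1-one, via monomethyl ketone 38 (not isolated)
Conditions: NaOMe (3 equiv), MeI (2.2 equiv), MeOH, 0 °C → rt; then dil. HCl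
Reagents that add atoms: iodomethane, CI
Why: C-methylation of the phenoxide-enolate; the second methyl group should enter at the carbon that already bears methyl, giving the stabilised enolised β-triketone (known dearomatising gem-dimethylation to acylfilicinic acids); other methylation levels are removed by chromatography.

Step 17
Reactants: 36 1-(2,4,6-trihydroxyphenyl)butan-1-one; 40 formaldehyde
Product: 42 3,3'-methylenebis(2,4,6-trihydroxybutyrophenone), via hydroxymethyl ketone 41 (not isolated)
Conditions: 37% aq. CH2O (1 equiv), 36 (4 equiv), 1% aq. NaOH, 0 °C → rt; then dil. HCl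
Reagents that add atoms: formaldehyde, C=O
Why: Phenol–formaldehyde condensation: hydroxymethylation, loss of hydroxide and conjugate addition of a second phenoxide; excess 36 limits chain growth and is recovered.

Step 18
Reactants: 39 2-butanoyl-3,5-dihydroxy-4,4-dimethylcyclohexa-2,5-dien-1-one; 43 N,N-dimethylmethyleneiminium iodide; 42 3,3'-methylenebis(2,4,6-trihydroxybutyrophenone)
Product: 46 ring A–B–C trimer 2-butanoyl-6-{3-butanoyl-5-[(3-butanoyl-2,4,6-trihydroxyphenyl)methyl]-2,4,6-trihydroxybenzyl}-3,5-dihydroxy-4,4-dimethylcyclohexa-2,5-dien-1-one, via ring A Mannich base 44 (not isolated), via ring A methylidene trione 45 (not isolated)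
Conditions: CH2=NMe2+ I− (0.95 equiv), NaOAc, MeCN, 0 °C; then 42 (3 equiv), 70 °C
Reagents that add atoms: N,N-dimethylmethyleneiminium iodide, C=[N+](C)C.[I-]
Why: Mannich reaction of the β-triketone with the preformed iminium salt, then retro-Michael loss of dimethylamine and conjugate addition of a free ring carbon of 42 with rearomatisation. 42 is symmetrical, so either ring may react, and its excess limits double alkylation.

Step 19
Reactants: 46 ring A–B–C trimer; 43 N,N-dimethylmethyleneiminium iodide
Product: 47 ring A–B–C trimer carrying CH2NMe2 on the free carbon of ring C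
Conditions: CH2=NMe2+ I− (1.05 equiv), NaOAc, MeCN–CH2Cl2, 0 °C → rt
Reagents that add atoms: N,N-dimethylmethyleneiminium iodide, C=[N+](C)C.[I-]
Why: Mannich aminomethylation of an acylphloroglucinol; ring C has the only unsubstituted nucleophilic carbon, and attack at a substituted carbon cannot rearomatise and should revert.

Step 20
Reactants: 33 tris-butanoyl ring D–E–F trimer; 47 ring A–B–C trimer carrying CH2NMe2 on ring C
Product: 49 target hexamer CNP0309827.0, via ring C quinone methide 48 (not isolated)
Conditions: 1,4-dioxane, 90 °C, Ar stream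
Reagents that add atoms: none
Why: Thermal extrusion of dimethylamine from a phenolic Mannich base gives the o-quinone methide of ring C, and the single free carbon on ring D of 33 adds to it in Michael fashion and rearomatises. Each partner has one reactive site, so only the C–D bridge of the target can form.

## Compound list

1 | 2,4,6-trihydroxybenzaldehyde | O=Cc1c(O)cc(O)cc1O | starting material
2 | benzyl bromide | BrCc1ccccc1 | starting material
3 | 2,4,6-tris(benzyloxy)benzaldehyde | O=Cc1c(OCc2ccccc2)cc(OCc3ccccc3)cc1OCc4ccccc4 | intermediate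
4 | ethynylmagnesium bromide | C#C[Mg]Br | starting material
5 | rac-1-[2,4,6-tris(benzyloxy)phenyl]prop-2-yn-1-ol | OC(C#C)c1c(OCc2ccccc2)cc(OCc3ccccc3)cc1OCc4ccccc4 | intermediate
6 | 1,3,5-tris(benzyloxy)-2-(prop-2-yn-1-yl)benzene | C#CCc1c(OCc2ccccc2)cc(OCc3ccccc3)cc1OCc4ccccc4 | intermediate
7 | tert-butyl hydroperoxide | CC(C)(C)OO | starting material
8 | chlorotriisopropylsilane | CC(C)[Si](Cl)(C(C)C)C(C)C | starting material
9 | lithium acetylide of 6 | [Li]C#CCc1c(OCc2ccccc2)cc(OCc3ccccc3)cc1OCc4ccccc4 | intermediate (not isolated)
10 | lithium 3-[2,4,6-tris(benzyloxy)phenyl]prop-1-yn-1-olate | [Li]OC#CCc1c(OCc2ccccc2)cc(OCc3ccccc3)cc1OCc4ccccc4 | intermediate (not isolated)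
11 | triisopropyl({3-[2,4,6-tris(benzyloxy)phenyl]prop-1-yn-1-yl}oxy)silane | CC(C)[Si](OC#CCc1c(OCc2ccccc2)cc(OCc3ccccc3)cc1OCc4ccccc4)(C(C)C)C(C)C | intermediate
12 | acetone | CC(C)=O | starting material
13 | ketene | C=C=O | intermediate (not isolated)
14 | 2-[2,4,6-tris(benzyloxy)benzyl]-3-(triisopropylsilyloxy)cyclobut-2-en-1-one | O=C1CC(O[Si](C(C)C)(C(C)C)C(C)C)=C1Cc2c(OCc3ccccc3)cc(OCc4ccccc4)cc2OCc5ccccc5 | intermediate
15 | 2-methylphloroglucinol (2-methylbenzene-1,3,5-triol) | Cc1c(O)cc(O)cc1O | starting material
16 | N,N-dimethylformamide | CN(C)C=O | starting material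
17 | N,N-dimethyl-1-(2,4,6-trihydroxy-3-methylphenyl)methaniminium chloride | C[N+](C)=Cc1c(O)cc(O)c(C)c1O.[Cl-] | intermediate (not isolated)
18 | 2,4,6-trihydroxy-3-methylbenzaldehyde | O=Cc1c(O)cc(O)c(C)c1O | intermediate
19 | 2,4,6-tris(benzyloxy)-3-methylbenzaldehyde | O=Cc1c(OCc2ccccc2)cc(OCc3ccccc3)c(C)c1OCc4ccccc4 | intermediate
20 | rac-1-[2,4,6-tris(benzyloxy)-3-methylphenyl]prop-2-yn-1-ol | OC(C#C)c1c(OCc2ccccc2)cc(OCc3ccccc3)c(C)c1OCc4ccccc4 | intermediate
21 | 1,3,5-tris(benzyloxy)-2-methyl-4-(prop-2-yn-1-yl)benzene | C#CCc1c(OCc2ccccc2)cc(OCc3ccccc3)c(C)c1OCc4ccccc4 | intermediate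
22 | lithium acetylide of 21 | [Li]C#CCc1c(OCc2ccccc2)cc(OCc3ccccc3)c(C)c1OCc4ccccc4 | intermediate (not isolated)
23 | lithium 3-[2,4,6-tris(benzyloxy)-3-methylphenyl]prop-1-yn-1-olate | [Li]OC#CCc1c(OCc2ccccc2)cc(OCc3ccccc3)c(C)c1OCc4ccccc4 | intermediate (not isolated)
24 | triisopropyl({3-[2,4,6-tris(benzyloxy)-3-methylphenyl]prop-1-yn-1-yl}oxy)silane | CC(C)[Si](OC#CCc1c(OCc2ccccc2)cc(OCc3ccccc3)c(C)c1OCc4ccccc4)(C(C)C)C(C)C | intermediate
25 | 2-[2,4,6-tris(benzyloxy)benzyl]-3-(triisopropylsilyloxy)buta-1,3-dien-1-one (siloxyvinylketene) | O=C=C(Cc1c(OCc2ccccc2)cc(OCc3ccccc3)cc1OCc4ccccc4)C(=C)O[Si](C(C)C)(C(C)C)C(C)C | intermediate (not isolated)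
26 | rac-4-[2,4,6-tris(benzyloxy)benzyl]-2-[2,4,6-tris(benzyloxy)-3-methylbenzyl]-3-(triisopropylsilyloxy)-4-[1-(triisopropylsilyloxy)ethenyl]cyclobut-2-en-1-one | O=C1C(Cc2c(OCc3ccccc3)cc(OCc4ccccc4)c(C)c2OCc5ccccc5)=C(O[Si](C(C)C)(C(C)C)C(C)C)C1(Cc6c(OCc7ccccc7)cc(OCc8ccccc8)cc6OCc9ccccc9)C(=C)O[Si](C(C)C)(C(C)C)C(C)C | intermediate (not isolated)
27 | (3E)-2-[2,4,6-tris(benzyloxy)-3-methylbenzyl]-4-[2,4,6-tris(benzyloxy)benzyl]-3,5-bis(triisopropylsilyloxy)hexa-1,3,5-trien-1-one (ketene-bearing carbon and siloxyvinyl group cis) | O=C=C(Cc1c(OCc2ccccc2)cc(OCc3ccccc3)c(C)c1OCc4ccccc4)/C(O[Si](C(C)C)(C(C)C)C(C)C)=C(\C(=C)O[Si](C(C)C)(C(C)C)C(C)C)Cc5c(OCc6ccccc6)cc(OCc7ccccc7)cc5OCc8ccccc8 | intermediate (not isolated)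
28 | 2-[2,4,6-tris(benzyloxy)-3-methylbenzyl]-4-[2,4,6-tris(benzyloxy)benzyl]-3,5-bis(triisopropylsilyloxy)cyclohexa-2,4-dien-1-one | O=C1CC(O[Si](C(C)C)(C(C)C)C(C)C)=C(Cc2c(OCc3ccccc3)cc(OCc4ccccc4)cc2OCc5ccccc5)C(O[Si](C(C)C)(C(C)C)C(C)C)=C1Cc6c(OCc7ccccc7)cc(OCc8ccccc8)c(C)c6OCc9ccccc9 | intermediate (not isolated)
29 | 2-[2,4,6-tris(benzyloxy)-3-methylbenzyl]-4-[2,4,6-tris(benzyloxy)benzyl]-3,5-bis(triisopropylsilyloxy)phenol | Oc1cc(O[Si](C(C)C)(C(C)C)C(C)C)c(Cc2c(OCc3ccccc3)cc(OCc4ccccc4)cc2OCc5ccccc5)c(O[Si](C(C)C)(C(C)C)C(C)C)c1Cc6c(OCc7ccccc7)cc(OCc8ccccc8)c(C)c6OCc9ccccc9 | intermediate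
30 | 2-[2,4,6-tris(benzyloxy)-3-methylbenzyl]-4-[2,4,6-tris(benzyloxy)benzyl]benzene-1,3,5-triol | Oc1cc(O)c(Cc2c(OCc3ccccc3)cc(OCc4ccccc4)cc2OCc5ccccc5)c(O)c1Cc6c(OCc7ccccc7)cc(OCc8ccccc8)c(C)c6OCc9ccccc9 | intermediate
31 | 2-(2,4,6-trihydroxy-3-methylbenzyl)-4-(2,4,6-trihydroxybenzyl)benzene-1,3,5-triol | Oc1cc(O)c(Cc2c(O)cc(O)cc2O)c(O)c1Cc3c(O)cc(O)c(C)c3O | intermediate
32 | butanoic anhydride | CCCC(=O)OC(=O)CCC | starting material
33 | 1-{3-[3-butanoyl-5-(3-butanoyl-2,4,6-trihydroxy-5-methylbenzyl)-2,4,6-trihydroxybenzyl]-2,4,6-trihydroxyphenyl}butan-1-one (tris-butanoyl ring D–E–F trimer) | CCCC(=O)c1c(O)cc(O)c(Cc2c(O)c(Cc3c(O)c(C)c(O)c(C(=O)CCC)c3O)c(O)c(C(=O)CCC)c2O)c1O | intermediate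
34 | phloroglucinol | Oc1cc(O)cc(O)c1 | starting material
35 | butanoyl chloride | CCCC(Cl)=O | starting material
36 | 1-(2,4,6-trihydroxyphenyl)butan-1-one | CCCC(=O)c1c(O)cc(O)cc1O | intermediate
37 | iodomethane | CI | starting material
38 | 1-(2,4,6-trihydroxy-3-methylphenyl)butan-1-one | CCCC(=O)c1c(O)cc(O)c(C)c1O | intermediate (not isolated)
39 | 2-butanoyl-3,5-dihydroxy-4,4-dimethylcyclohexa-2,5-dien-1-one (butanoylfilicinic acid) | CCCC(=O)C1=C(O)C(C)(C)C(O)=CC1=O | intermediate
40 | formaldehyde | C=O | starting material
41 | 1-[2,4,6-trihydroxy-3-(hydroxymethyl)phenyl]butan-1-one | CCCC(=O)c1c(O)cc(O)c(CO)c1O | intermediate (not isolated)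
42 | 3,3'-methylenebis(2,4,6-trihydroxybutyrophenone) | CCCC(=O)c1c(O)cc(O)c(Cc2c(O)cc(O)c(C(=O)CCC)c2O)c1O | intermediate
43 | N,N-dimethylmethyleneiminium iodide | C=[N+](C)C.[I-] | starting material
44 | 2-butanoyl-6-[(dimethylamino)methyl]-3,5-dihydroxy-4,4-dimethylcyclohexa-2,5-dien-1-one | CCCC(=O)C1=C(O)C(C)(C)C(O)=C(CN(C)C)C1=O | intermediate (not isolated)
45 | 2-butanoyl-3-hydroxy-4,4-dimethyl-6-methylidenecyclohex-2-ene-1,5-dione | CCCC(=O)C1=C(O)C(C)(C)C(=O)C(=C)C1=O | intermediate (not isolated)
46 | ring A–B–C trimer: 2-butanoyl-6-{3-butanoyl-5-[(3-butanoyl-2,4,6-trihydroxyphenyl)methyl]-2,4,6-trihydroxybenzyl}-3,5-dihydroxy-4,4-dimethylcyclohexa-2,5-dien-1-one | CCCC(=O)C1=C(O)C(C)(C)C(O)=C(Cc2c(O)c(Cc3c(O)cc(O)c(C(=O)CCC)c3O)c(O)c(C(=O)CCC)c2O)C1=O | intermediate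
47 | ring A–B–C trimer with (dimethylamino)methyl on the free carbon of ring C | CCCC(=O)C1=C(O)C(C)(C)C(O)=C(Cc2c(O)c(Cc3c(O)c(CN(C)C)c(O)c(C(=O)CCC)c3O)c(O)c(C(=O)CCC)c2O)C1=O | intermediate
48 | ring A–B–C trimer with ring C as 6-methylidenecyclohexa-2,4-dienone (o-quinone methide) | CCCC(=O)C1=C(O)C(C)(C)C(O)=C(Cc2c(O)c(CC3=C(O)C(C(=O)CCC)=C(O)C(=C)C3=O)c(O)c(C(=O)CCC)c2O)C1=O | intermediate (not isolated)
49 | CNP0309827.0: 2-butanoylfilicinic acid (ring A) joined through five CH2 bridges in a linear chain to four 3-butanoyl-2,4,6-trihydroxy-1,5-phenylene units (rings B to E) and a terminal 3-butanoyl-2,4,6-trihydroxy-5-methylphenyl unit (ring F) | CCCC(=O)C1=C(O)C(C)(C)C(O)=C(Cc2c(O)c(Cc3c(O)c(Cc4c(O)c(Cc5c(O)c(Cc6c(O)c(C)c(O)c(C(=O)CCC)c6O)c(O)c(C(=O)CCC)c5O)c(O)c(C(=O)CCC)c4O)c(O)c(C(=O)CCC)c3O)c(O)c(C(=O)CCC)c2O)C1=O | target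

## Step count and least certain steps

Total: 20 steps. Longest linear sequence: 10 steps (steps 1 to 5, 11 to 14 and 20; the ring F branch, steps 6 to 10, 11 to 14 and 20, is equally long).

Step 11 (key step). The most likely failure is that bimolecular capture of the short-lived siloxyvinylketene is too slow, because both reacting carbons carry 2,6-bis(benzyloxy)benzyl groups and a crowded quaternary carbon must form. The ketene would then be lost by dimerisation or by acylating the product phenol. The fallback gives up the annulation and builds the same core by Friedel–Crafts benzylation, setting out from 3, 19 and 34 and returning at 30: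
- 3 is reduced with NaBH4 to [2,4,6-tris(benzyloxy)phenyl]methanol F1.
- F1 is added slowly to excess 34 with catalytic CF3CO2H in MeCN at 0 °C, where its stabilised benzylic cation alkylates the ring to 2-[2,4,6-tris(benzyloxy)benzyl]benzene-1,3,5-triol F2.
- 19 is reduced likewise to [2,4,6-tris(benzyloxy)-3-methylphenyl]methanol F3.
- F3 alkylates one of the two equivalent free carbons of F2 to give 30.

Step 14. The most likely failure is acid-promoted ipso-protonation with migration or loss of the two CH2 bridges, or cyclodehydration of neighbouring phenols, together with a second acylation on ring D or incomplete O-to-C shift. The fallback is a Houben–Hoesch acylation, setting out from 31 and returning at 33. Butyronitrile, ZnCl2 and HCl in Et2O–dioxane at 0 °C should give the tris(ketiminium) trichloride F4, in which each ring takes one unit because the iminium group deactivates strongly and oxygen is not acylated. Warm water then hydrolyses F4 to 33.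

Step 20. The most likely failure is retro-Michael reopening of existing bridges at the temperature needed for amine extrusion, in the presence of liberated amine, so that the oligomer sequence scrambles; slow capture by the deactivated ring D carbon would make this worse. The fallback reverses the roles and triggers the quinone methide by charge at low temperature, setting out from 33 and 46 and returning at 49:
- 33 is aminomethylated with 43 to the ring D Mannich base F5.
- F5 is quaternised with MeI to the trimethylammonium iodide F6.
- F6 is treated with 46 and NaHCO3 in MeCN at 0 to 25 °C, where elimination of trimethylamine and capture by the free ring C carbon of 46 give 49 without heating.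

Steps 3 and 9. The most likely failure is capture of the propargylic cation at the wrong terminus (allene formation) or by another arene ring, because the benzylic carbon is flanked by two benzyloxy groups; acid loss of benzyl groups is a lesser risk. The fallback avoids the cation by making the ynolate from an arylacetate, setting out from 3 and returning at 11:
- Knoevenagel condensation of 3 with methyl (methylthio)methyl sulfoxide (benzyltrimethylammonium hydroxide, THF, reflux) gives 1-(methylsulfanyl)-1-(methylsulfinyl)-2-[2,4,6-tris(benzyloxy)phenyl]ethene F7.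
- HCl in ethanol converts F7 into ethyl [2,4,6-tris(benzyloxy)phenyl]acetate F8.
- Kowalski ester homologation of F8 (CH2Br2, lithium 2,2,6,6-tetramethylpiperidide, THF, −78 °C, then n-BuLi, −78 → 0 °C) gives ynolate 10, which 8 silylates to 11.
- The same operations from 19, through 1-(methylsulfanyl)-1-(methylsulfinyl)-2-[2,4,6-tris(benzyloxy)-3-methylphenyl]ethene F9 and ethyl [2,4,6-tris(benzyloxy)-3-methylphenyl]acetate F10, give 23 and then 24.

Step 18. The most likely failure is over-alkylation of the symmetrical dimer at both free carbons, or exchange of the aminomethyl group leading to self-coupling of ring A units. The fallback builds the trimer one ring at a time with the cheap monomer in large excess, setting out from 39 and returning at 46: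
- 44, made from 39 and 43, is heated with excess 36 to give the ring A–B dimer 2-butanoyl-6-(3-butanoyl-2,4,6-trihydroxybenzyl)-3,5-dihydroxy-4,4-dimethylcyclohexa-2,5-dien-1-one F11.
- F11 is aminomethylated with 43 on ring B to the Mannich base F12.
- F12 is heated with excess 36 to give 46.

## Further compounds

F1 | step 11 | [2,4,6-tris(benzyloxy)phenyl]methanol | OCc1c(OCc2ccccc2)cc(OCc3ccccc3)cc1OCc4ccccc4
F2 | step 11 | 2-[2,4,6-tris(benzyloxy)benzyl]benzene-1,3,5-triol | Oc1cc(O)c(Cc2c(OCc3ccccc3)cc(OCc4ccccc4)cc2OCc5ccccc5)c(O)c1
F3 | step 11 | [2,4,6-tris(benzyloxy)-3-methylphenyl]methanol | OCc1c(OCc2ccccc2)cc(OCc3ccccc3)c(C)c1OCc4ccccc4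
F4 | step 14 | tris(ketiminium) trichloride of 33 | CCCC(=[NH2+])c1c(O)cc(O)c(Cc2c(O)c(Cc3c(O)c(C)c(O)c(C(=[NH2+])CCC)c3O)c(O)c(C(=[NH2+])CCC)c2O)c1O.[Cl-].[Cl-].[Cl-]
F5 | step 20 | ring D Mannich base of 33 | CCCC(=O)c1c(O)c(CN(C)C)c(O)c(Cc2c(O)c(Cc3c(O)c(C)c(O)c(C(=O)CCC)c3O)c(O)c(C(=O)CCC)c2O)c1O
F6 | step 20 | ring D trimethylammoniomethyl derivative of 33, iodide | CCCC(=O)c1c(O)c(C[N+](C)(C)C)c(O)c(Cc2c(O)c(Cc3c(O)c(C)c(O)c(C(=O)CCC)c3O)c(O)c(C(=O)CCC)c2O)c1O.[I-]
F7 | step 3 | 1-(methylsulfanyl)-1-(methylsulfinyl)-2-[2,4,6-tris(benzyloxy)phenyl]ethene (E/Z mixture, racemic at sulfur) | CSC(=Cc1c(OCc2ccccc2)cc(OCc3ccccc3)cc1OCc4ccccc4)S(C)=O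
F8 | step 3 | ethyl [2,4,6-tris(benzyloxy)phenyl]acetate | CCOC(=O)Cc1c(OCc2ccccc2)cc(OCc3ccccc3)cc1OCc4ccccc4
F9 | step 9 | 1-(methylsulfanyl)-1-(methylsulfinyl)-2-[2,4,6-tris(benzyloxy)-3-methylphenyl]ethene (E/Z mixture, racemic at sulfur) | CSC(=Cc1c(OCc2ccccc2)cc(OCc3ccccc3)c(C)c1OCc4ccccc4)S(C)=O
F10 | step 9 | ethyl [2,4,6-tris(benzyloxy)-3-methylphenyl]acetate | CCOC(=O)Cc1c(OCc2ccccc2)cc(OCc3ccccc3)c(C)c1OCc4ccccc4
F11 | step 18 | 2-butanoyl-6-(3-butanoyl-2,4,6-trihydroxybenzyl)-3,5-dihydroxy-4,4-dimethylcyclohexa-2,5-dien-1-one | CCCC(=O)C1=C(O)C(C)(C)C(O)=C(Cc2c(O)cc(O)c(C(=O)CCC)c2O)C1=O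
F12 | step 18 | ring B Mannich base of F11 | CCCC(=O)C1=C(O)C(C)(C)C(O)=C(Cc2c(O)c(CN(C)C)c(O)c(C(=O)CCC)c2O)C1=O
A1 | alternative 1 | 3,3'-methylenebis[4-hydroxy-6-(2-oxopentyl)-2H-pyran-2-one] | CCCC(=O)CC1=CC(O)=C(CC2=C(O)C=C(CC(=O)CCC)OC2=O)C(=O)O1
A2 | alternative 1 | 3,3'-methylenebis(2,4,6-trihydroxybutyrophenone) | CCCC(=O)c1c(O)cc(O)c(Cc2c(O)cc(O)c(C(=O)CCC)c2O)c1O
A3 | alternative 2 | 3-methyl-5-[2,4,6-tris(benzyloxy)benzyl]oxane-2,4,6-trione (enolisable, configuration undefined) | CC1C(=O)OC(=O)C(Cc2c(OCc3ccccc3)cc(OCc4ccccc4)cc2OCc5ccccc5)C1=O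
A4 | alternative 2 | 1-ethoxyhex-1-yn-3-one | CCCC(=O)C#COCC
A5 | alternative 2 | 1-{2-ethoxy-4,6-dihydroxy-3-methyl-5-[2,4,6-tris(benzyloxy)benzyl]phenyl}butan-1-one | CCCC(=O)c1c(O)c(Cc2c(OCc3ccccc3)cc(OCc4ccccc4)cc2OCc5ccccc5)c(O)c(C)c1OCC
A6 | alternative 3 | methyl 2,2-dimethyl-3,5,7-trioxo-4-[2,4,6-tris(benzyloxy)benzyl]decanoate (racemic, enolisable) | CCCC(=O)CC(=O)C(Cc1c(OCc2ccccc2)cc(OCc3ccccc3)cc1OCc4ccccc4)C(=O)C(C)(C)C(=O)OC
A7 | alternative 3 | 2-butanoyl-3,5-dihydroxy-4,4-dimethyl-6-[2,4,6-tris(benzyloxy)benzyl]cyclohexa-2,5-dien-1-one | CCCC(=O)C1=C(O)C(C)(C)C(O)=C(Cc2c(OCc3ccccc3)cc(OCc4ccccc4)cc2OCc5ccccc5)C1=O
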